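(The runs come from a simulation for an exercise, noise included.)

Partner over scavenger, both as charged, is the charge ratio 0.667, the number I carry through this flask, which is the birch run followed on. Suppose each coupling takes one partner and one scavenger. A ratio below one then makes partner the limiting reagent, and the share of scavenger left at the stop is one minus the ratio, here 33.3 %.

the same everywhere: starting material 0.46 M

| charge | partner | scavenger | temperature | remark | time |
|---|---|---|---|---|---|
| birch | 0.80 equiv | 1.2 equiv | −20 °C | the very flask that is asked about, followed so far |  |
| elm | 1.2 equiv | 1.2 equiv | −25 °C | run made earlier |  |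
| flask | 0.800 equiv | 1.20 equiv | −20 °C |  | 40 min |

birch run (percent of the starting material charged)

| time / min | double product / % |
|---|---|
| 3.00 | 24.9 |
| 5.00 | 25.4 |
| 8.00 | 25.9 |
| 12.0 | 25.3 |
| 15.0 | 25.5 |
| 25.0 | 25.1 |
| 40.0 | 25.0 |

elm run (percent of the starting material charged)

| time / s | double product / % |
|---|---|
| 10.0 | 5.4 |
| 15.0 | 9.1 |
| 20.0 | 13.4 |
| 30.0 | 19.8 |
| 40.0 | 24.2 |
| 50.0 | 28.8 |

(each reading ± 0.3 percentage points)

- alpha: at 40 min take out 90 % of the double product then present, then wait 40 min
- delta: at 40 min raise the temperature by 20 K, then wait 40 min
- gamma: at 40 min add partner, 100 % of the amount charged, then wait 40 min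
- beta: change nothing and wait 40 min more

* double product, in percent of the starting material first charged, at 40 min
* which option adds most double product ("none" when 2 percentage points or less is all one gets) (alpha / delta / gamma / beta / none)
* double product present, with what was taken out counted in, in percent of the starting material first charged, after delta
* double product present, with what was taken out counted in, in percent of the starting material first charged, after gamma

- double product taken out counts as made
- the numbers in the tables scatter by 0.3 percentage points (one standard deviation)
- additions bring no volume worth counting

The birch readings lie flat, from 24.9 % at 3.00 min to 25.0 % at 40.0 min. Elm, at −25 °C and with the ratio 1.00, reaches 28.8 % at 50.0 s, higher than that plateau, so the plateau looks like a shortage of partner.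

Two chemists agree on this much, and so both expect beta, alpha and delta to add nothing and gamma to add. They part over gamma, which lifts the ratio to 1.33. The first holds a ceiling view: coupling stops with the scavenger, so the part of the ratio above one, 0.333 of a scavenger charge, never couples. The second holds a ledger view: every partner charged couples, and the scavenger merely clears up behind it, so that 0.333 couples as well. The readings test neither view, since no run has a ratio above one. I side with the ledger, and I commit to 33.3 % of the scavenger remaining at the stop and to a gamma figure above the ceiling's.

The forecast, on the ceiling side, gives 25.3 % now, gamma as best, 25.3 % after delta and 47 % after gamma, and adds “This cap is untested”.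

The flask gives 25.4 %, with gamma best at 28 percentage points gained, against 0 points for alpha, 0 points for delta and 0 points for beta. It stands at 25.4 % after delta and 53.5 % after gamma.

    starting material + partner → single product + released group (k = 0.0789 M⁻¹ s⁻¹, Ea = 37.0 kJ mol⁻¹)
    partner + single product → double product + released group (k = 0.178 M⁻¹ s⁻¹, Ea = 54.0 kJ mol⁻¹)
    partner + double product → tris adduct + released group (k = 0.0207 M⁻¹ s⁻¹, Ea = 55.0 kJ mol⁻¹)
    partner + tris adduct → tetra adduct + released group (k = 0.0919 M⁻¹ s⁻¹, Ea = 48.0 kJ mol⁻¹)
    starting material + released group ⇌ idle adduct, settled at all times (K = 1.21 M⁻¹, ΔH = −9.00 kJ mol⁻¹)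
    scavenger + released group → scavenged by-product (k = 5.42 M⁻¹ s⁻¹, Ea = 41.0 kJ mol⁻¹)
    (constants at −20 °C)

At 40.0 min the flask holds partner 0 % and scavenger 33.3 % of its charge, as one minus 0.667 gave. At this ratio the ceiling and the ledger count the same couplings, so this flask favours neither view. The neighbouring flask with 2.00 equiv of partner has the ratio 1.67, so 0.667 of a scavenger charge should couple beyond the scavenger. That neighbour ends with partner 0 % and scavenger 0 %, and free released group stands to scavenged by-product as 0.634, with 3.88 % as idle adduct and double product at 58.3 %.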